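**Route numbering used throughout:** ring-B phenol 7 (from olivetol 1 via 3, 4, 5), pyranone tosylate 11 (from 8 via 9, 10), aryloxypyranone 12, ketene acetal 15 (from 13 via 14), benzoate 18, Weinreb amide 20 (from 19), keto ester 22, protected isocoumarin 23, target 24.

## The problem

The target 24 is a 3-pentylisocoumarin with a free hydroxyl at C6 and, at C8, an ether link to a second, fully substituted benzene ring (ring B: ether oxygen at C1', OH at C2', OMe at C4', pentyl at C6'). It has no stereocentre, so the difficulties are regiochemical and steric. The diaryl ether oxygen lies between three ortho substituents (C8a with the lactone carbonyl on ring A, and the C2' hydroxyl and C6' pentyl group on ring B). Both rings are electron-rich, so joining two finished arenes by nucleophilic aromatic substitution or copper coupling is the least promising construction. Four aromatic oxygens must end in three different states (two free phenols, one methyl ether, one diaryl ether), so the C6 and C2' oxygens need a protecting group that comes off without touching the C4' methyl ether. The enol lactone opens with hydroxide or alkoxide, its C3–C4 double bond can be reduced, and the 4-alkoxyphenol motif of ring B is easily oxidised, so the end game must be mild and non-basic. The feature that opens the problem is that ring A is a masked orsellinate. C8a (bearing C1), C8 (bearing the ether oxygen), C7 and C4a (bearing C4) correspond to C5, C4, C3 and C6 of a 6-methyl-2-pyranone-5-carboxylate, and C5 and C6 of ring A can come from a ketene acetal. The pyranone C4 is a vinylogous acyl carbon, so it can take up even a hindered phenoxide by addition–elimination.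

## Retrosynthesis

**24 from 23.** The two O–benzyl bonds are cut last. Benzyl is preferred to methyl, which could not be told from the C4' methyl ether, and to silyl, which would not survive the amide base and acid of the preceding steps. The forward reaction must cleave two aryl benzyl ethers while sparing an unchelated aryl methyl ether, the diaryl ether and the enol lactone; a boron Lewis acid with a cation scavenger at low temperature meets this.

**23 from 22, and 22 from 18 and 20.** The lactone C1–O2 bond and the C3–C4 bond are cut. This leads to the ortho-toluate 18 and the six-carbon acyl donor 20, itself one step from the acid chloride 19. The cut uses the C4a methyl group that the pyranone supplies at no cost. An alkyne cyclisation would need a halide at C4a, and a homophthalate would need an extra carboxyl carbon. The forward steps require lithiation only at the ester-activated methyl group, clean mono-acylation, and closure through the enol oxygen, not through carbon.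

**18 from 12 and 15 (key disconnection).** Ring A is cut at C6–C7 and C4a–C5 (the C3–C4 and C5–C6 bonds of benzoate 18). The four remaining ring carbons, the ester, the methyl group and the aryloxy group belong to pyranone 12, and the C5–C6 unit with its oxygen belongs to ketene acetal 15. The aromatic ring is thus built around the ether oxygen, so no aryl–oxygen coupling is needed, and the oxygen pattern of ring A follows from the polarity of the two partners. The forward reaction must be regioselective and must proceed despite the donor at pyranone C4. Decarboxylation and loss of one benzyloxy group as the alcohol then complete the aromatisation.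

**12 from 11 and 7.** The pyranone C4–O bond is cut. Compared with making the same oxygen bridge between two benzene rings, the electrophile is a vinylogous sulfonate conjugated to the lactone carbonyl. The forward reaction requires attack of the phenoxide of 7 at C4, not at sulfur or at C6.

**11 from 10, 9 and 8.** The sulfonate goes back to hydroxypyranone 10, whose lactone O–C bond is cut to the acyclic tricarbonyl compound 9. The acetyl group of 9 is removed to reach the symmetrical keto diester 8. The ring can close only one way through oxygen, so three simple operations give a fully substituted pyranone.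

**7 from 5, 4, 3 and 1.** The C1'–O bond of phenol 7 is traced to the formyl group of aldehyde 5 by peracid oxidation via formate 6. The benzyl and methyl ethers are removed in turn (4, then 3), and the formyl group is removed to reach olivetol 1. The formyl group marks the carbon that must carry the ether oxygen, and its hydrogen bond to the neighbouring hydroxyl differentiates the two phenols of 3. A route through a free catechol would instead depend on a selective monoprotection. The forward steps rely on the known preference for formylation next to the alkyl chain and for alkylation of the non-chelated hydroxyl.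

**15 from 14 and 13.** The ketene acetal double bond is made by dehydrobromination of bromoacetal 14, which comes from the commercial dimethyl acetal 13 by acetal exchange. Two benzyl groups are chosen so that either alkoxy group can be lost on aromatisation with the same result.

## Roads not taken

**Alternative 1: ring B from an aryloxymalonate.** Ring B is cut at C1'–C6' and C2'–C3'. The precursors are the aryloxymalonate dimethyl 2-{[6-(benzyloxy)-1-oxo-3-pentyl-1H-isochromen-8-yl]oxy}propanedioate A3 and the enone (E)-non-3-en-2-one A2. With an alkoxide base the malonate carbon would add to the β-carbon of A2 and the methyl ketone enolate would close onto one ester. The product is the cyclohexane-1,3-dione methyl 1-{[6-(benzyloxy)-1-oxo-3-pentyl-1H-isochromen-8-yl]oxy}-2,4-dioxo-6-pentylcyclohexane-1-carboxylate A1, as a mixture of diastereomers.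
- Merits: it also builds a ring around the ether oxygen, it uses a cheap acyclic partner, and it does not need olivetol 1. In the ring-B branch it is shorter on paper than the chosen plan.
- Weak points: A1 is still three operations from an arene. The ester on the quaternary carbon must be removed, and saponification would also open the enol lactone. The dione must be dehydrogenated. The C4' oxygen must then be methylated in preference to the C2' oxygen with little bias.
- Further weak points: the Michael addition forms a quaternary carbon next to a tertiary one under alkoxide, which threatens the lactone. A3 itself requires alkylation of a chelated peri hydroxyl.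
- Comparison: the chosen plan is longer in the ring-B branch, but all three ring-B oxygens are in their final, differentiated state before the two halves meet, and no redox step or selective methylation follows the coupling.

**Alternative 2: aryne insertion to a fluorinated homophthalate.** Ring A is cut at C4a–C4 and C8a–C1. Fluoride would release an aryne from 5-(benzyloxy)-3-fluoro-2-(trimethylsilyl)phenyl trifluoromethanesulfonate A5. A malonate carbanion would add meta to fluorine, and the aryl anion would take over one ester group. The product is methyl 4-(benzyloxy)-2-fluoro-6-(2-methoxy-2-oxoethyl)benzoate A4. The fluoride of A4 would then be displaced by the phenoxide of 7, and the homophthalate would be C-acylated with 19 and lactonised with decarboxylation.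
- Merits: one step places both carbon substituents of ring A with fluorine-controlled regiochemistry. The homophthalate route to the isocoumarin needs no lateral lithiation, and in that respect it is better than the chosen plan.
- Weak points: the hindered ether is made by substitution at a fluoride activated by a single ortho ester, with a di-ortho-substituted phenoxide. The base would first deprotonate the acidic homophthalate methylene and make the ring electron-rich. A5 takes several steps, and decarboxylative acylation is harsh on benzyl ethers.
- Comparison: the chosen plan accepts a lateral lithiation, and in return forms the critical C–O bond on a vinylogous sulfonate and not on an arene.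

**Alternative 3: biomimetic aldol aromatisation.** The cut is at C4a–C8a and C1–O2. The precursor is 4-[2-(benzyloxy)-4-methoxy-6-pentylphenoxy]-6-(2,4-dioxononyl)-2H-pyran-2-one A7. An alkoxide would open the pyranone, aldol condensation would close and aromatise ring A, and the C3 enol oxygen would close the lactone. The product is 8-[2-(benzyloxy)-4-methoxy-6-pentylphenoxy]-6-hydroxy-3-pentyl-1H-isochromen-1-one A6, one debenzylation from 24.
- Merits: it is the shortest route, perhaps three or four steps fewer. It uses the same phenoxide addition–elimination on a pyranone, closes two rings in one flask, and delivers the C6 hydroxyl unprotected.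
- Weak points: the aryloxy group of A7 sits on a vinylogous ester carbon, so the alkoxide that opens the lactone can also add there and expel the phenoxide of 7. The opened tetracarbonyl chain has several competing cyclisation modes. A7 must be made by acylating a pyranone methyl group at a stage with several acidic sites.
- Comparison: the chosen plan pays in step count for ring formation with one plausible regiochemistry, and for an aryloxy group that meets no nucleophile once installed.

Key step: step 11

## Route

Remark: the target is achiral. The only stereocentres on the route are the two bridgeheads of the transient cycloadduct 16 (racemic), and they are lost on decarboxylation.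

Step 1
Reactants: 1 olivetol (5-pentylbenzene-1,3-diol)
Product: 3 2,4-dihydroxy-6-pentylbenzaldehyde, via iminium chloride 2 (not isolated)
Conditions: POCl3, DMF, 0 °C → rt; then H2O, 50 °C
Reagents that add atoms: N,N-dimethylformamide CN(C)C=O; water O
Why: Vilsmeier–Haack formylation of a resorcinol; the chloroiminium ion should attack mainly the carbon para to one hydroxyl and ortho to the other (next to the pentyl chain), as is usual for 5-alkylresorcinols, and the minor 2,6-dihydroxy isomer is removed on purification.

Step 2
Reactants: 3 2,4-dihydroxy-6-pentylbenzaldehyde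
Product: 4 2-hydroxy-4-methoxy-6-pentylbenzaldehyde
Conditions: MeI (1.05 equiv), K2CO3 (1.1 equiv), acetone, rt
Reagents that add atoms: iodomethane CI
Why: Williamson etherification; the 2-hydroxyl is held in a hydrogen bond to the aldehyde, so the more acidic para hydroxyl should be alkylated selectively, as is standard for 2,4-dihydroxybenzaldehydes.

Step 3
Reactants: 4 2-hydroxy-4-methoxy-6-pentylbenzaldehyde
Product: 5 2-(benzyloxy)-4-methoxy-6-pentylbenzaldehyde
Conditions: BnBr, K2CO3, DMF, 60 °C
Reagents that add atoms: benzyl bromide BrCc1ccccc1
Why: Williamson etherification of the remaining chelated phenol under more forcing conditions; no other nucleophilic site is present.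

Step 4
Reactants: 5 2-(benzyloxy)-4-methoxy-6-pentylbenzaldehyde
Product: 7 2-(benzyloxy)-4-methoxy-6-pentylphenol, via aryl formate 6 (not isolated)
Conditions: mCPBA, CH2Cl2, 0 °C → rt; then K2CO3, MeOH, rt
Reagents that add atoms: 3-chloroperoxybenzoic acid OOC(=O)c1cccc(Cl)c1
Why: Baeyer–Villiger oxidation of an electron-rich benzaldehyde (Dakin-type) with aryl migration, followed by methanolysis of the formate; the oxygen enters at the former formyl carbon, so the pattern of ring B is fixed without any selective protection.

Step 5
Reactants: 8 dimethyl 3-oxopentanedioate
Product: 9 dimethyl 2-acetyl-3-oxopentanedioate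
Conditions: AcCl, MgCl2, pyridine, CH2Cl2, 0 °C → rt; then 1 M HCl
Reagents that add atoms: acetyl chloride CC(Cl)=O
Why: C-acylation of a β-keto ester by soft enolisation; the magnesium chelate of the product is unreactive, so mono-C-acetylation is expected in preference to O-acylation or double acylation.

Step 6
Reactants: 9 dimethyl 2-acetyl-3-oxopentanedioate
Product: 10 methyl 4-hydroxy-6-methyl-2-oxo-2H-pyran-5-carboxylate
Conditions: conc. H2SO4, 0 °C → rt; then ice-water
Reagents that add atoms: none
Why: Acid-induced lactonisation in which the enol oxygen of the acetyl group attacks the remote ester (6-exo-trig), the only ring size open to an oxygen nucleophile in 9; this is the classical closure of acylated acetonedicarboxylates to 4-hydroxy-2-pyranones.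

Step 7
Reactants: 10 methyl 4-hydroxy-6-methyl-2-oxo-2H-pyran-5-carboxylate
Product: 11 methyl 6-methyl-4-[(4-methylbenzenesulfonyl)oxy]-2-oxo-2H-pyran-5-carboxylate
Conditions: TsCl, Et3N, CH2Cl2, 0 °C → rt
Reagents that add atoms: 4-methylbenzenesulfonyl chloride Cc1ccc(cc1)S(Cl)(=O)=O
Why: O-sulfonylation of the vinylogous acid; 4-hydroxy-2-pyranones are routinely converted into their 4-sulfonates in this way.

Step 8
Reactants: 11 methyl 6-methyl-4-[(4-methylbenzenesulfonyl)oxy]-2-oxo-2H-pyran-5-carboxylate; 7 2-(benzyloxy)-4-methoxy-6-pentylphenol
Product: 12 methyl 4-[2-(benzyloxy)-4-methoxy-6-pentylphenoxy]-6-methyl-2-oxo-2H-pyran-5-carboxylate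
Conditions: Cs2CO3, MeCN, rt → 50 °C, under argon
Reagents that add atoms: none
Why: Addition–elimination (vinylogous acyl substitution) of the phenoxide at C4, which is the β-carbon of the lactone carbonyl and carries the sulfonate leaving group; this is the known reactivity of 4-sulfonyloxy-2-pyranones and coumarins towards O-, N- and S-nucleophiles.

Step 9
Reactants: 13 2-bromo-1,1-dimethoxyethane
Product: 14 2-bromo-1,1-bis(benzyloxy)ethane
Conditions: BnOH (2.2 equiv), TsOH·H2O (cat.), cyclohexane, reflux, MeOH distilled off
Reagents that add atoms: benzyl alcohol OCc1ccccc1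
Why: Acid-catalysed acetal exchange driven to completion by removal of the volatile alcohol.

Step 10
Reactants: 14 2-bromo-1,1-bis(benzyloxy)ethane
Product: 15 1,1-bis(benzyloxy)ethene
Conditions: KOtBu, THF, 0 °C → rt; filtration, short-path distillation under high vacuum, stored over K2CO3
Reagents that add atoms: none
Why: E2 dehydrobromination of a bromoacetaldehyde acetal with a bulky alkoxide, the standard preparation of ketene acetals; substitution at the hindered carbon next to the acetal is not expected to compete.

Step 11
Reactants: 12 methyl 4-[2-(benzyloxy)-4-methoxy-6-pentylphenoxy]-6-methyl-2-oxo-2H-pyran-5-carboxylate; 15 1,1-bis(benzyloxy)ethene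
Product: 18 methyl 4-(benzyloxy)-2-[2-(benzyloxy)-4-methoxy-6-pentylphenoxy]-6-methylbenzoate, via bridged lactone 16 (not isolated), via cyclohexadiene 17 (not isolated)
Conditions: 15 (3 equiv), toluene, 110 °C, sealed tube
Reagents that add atoms: none
Why: The electron-poor diene of 12 (C3=C4–C5=C6) and the electron-rich alkene 15 combine in an inverse-electron-demand Diels–Alder reaction of polar, asynchronous character, in which the CH2 terminus of 15 bonds to C6 and the acetal carbon to C3, giving the bridged lactone 16. Retro-[4+2] loss of CO2 from 16 gives cyclohexadiene 17, and 1,2-elimination of benzyl alcohol from 17 gives the benzene ring. The closest known reaction type is the conversion of 2-pyranone-5-carboxylates, including 4-alkoxy-6-methyl ones, into 4-alkoxybenzoates with ketene acetals. Ring A closes by an intermolecular [4+2] cycloaddition that forms the C3–C4 and C5–C6 bonds of 18 (C6–C7 and C4a–C5 of the isocoumarin) in one operation. No stereocentre remains, because the two bridgehead centres of 16 disappear with the CO2. The selectivity needed is regiochemical: C6 is the β-carbon of the C5 ester and the far end of the vinylogous lactone, while the C4 aryloxy group makes C3 the electron-richer terminus, so the benzyloxy carbon should end up para to the ester carbon. Because both acetal oxygens carry benzyl, either elimination gives the same ether. The aryloxy donor lowers the reactivity of the diene, hence the excess of 15 and the temperature.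

Step 12
Reactants: 19 hexanoyl chloride
Product: 20 N-methoxy-N-methylhexanamide
Conditions: MeNH(OMe)·HCl, Et3N, CH2Cl2, 0 °C → rt
Reagents that add atoms: N,O-dimethylhydroxylamine hydrochloride CNOC.Cl
Why: Acylation of the hydroxylamine by the acid chloride gives the Weinreb amide.

Step 13
Reactants: 18 methyl 4-(benzyloxy)-2-[2-(benzyloxy)-4-methoxy-6-pentylphenoxy]-6-methylbenzoate; 20 N-methoxy-N-methylhexanamide
Product: 22 methyl 4-(benzyloxy)-2-[2-(benzyloxy)-4-methoxy-6-pentylphenoxy]-6-(2-oxoheptyl)benzoate, via benzylic lithium compound 21 (not isolated)
Conditions: LiN(iPr)2 (1.2 equiv), THF, −78 °C; then 20, −78 → −20 °C; then 1 M HCl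
Reagents that add atoms: none
Why: Lateral lithiation of an ortho-toluate ester (the methyl group is the only position conjugated to the ester) followed by Weinreb ketone synthesis; the chelated tetrahedral adduct survives until work-up, so neither over-addition nor proton transfer from the product ketone should interfere.

Step 14
Reactants: 22 methyl 4-(benzyloxy)-2-[2-(benzyloxy)-4-methoxy-6-pentylphenoxy]-6-(2-oxoheptyl)benzoate
Product: 23 6-(benzyloxy)-8-[2-(benzyloxy)-4-methoxy-6-pentylphenoxy]-3-pentyl-1H-isochromen-1-one
Conditions: TsOH·H2O (cat.), toluene, reflux
Reagents that add atoms: none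
Why: Acid-catalysed enol lactonisation (6-exo-trig attack of the enol oxygen on the ester, loss of methanol) gives the isocoumarin; acid is chosen over base to avoid Claisen-type closure through carbon to a naphthalenediol.

Step 15
Reactants: 23 6-(benzyloxy)-8-[2-(benzyloxy)-4-methoxy-6-pentylphenoxy]-3-pentyl-1H-isochromen-1-one
Product: 24 6-hydroxy-8-(2-hydroxy-4-methoxy-6-pentylphenoxy)-3-pentyl-1H-isochromen-1-one
Conditions: BCl3, C6HMe5, CH2Cl2, −78 °C; then MeOH, H2O
Reagents that add atoms: none
Why: Lewis acid cleavage of aryl benzyl ethers with pentamethylbenzene as a non-basic benzyl cation scavenger; at −78 °C the unchelated C4' methyl ether, the diaryl ether and the enol lactone should be left intact.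

## Compound list

1 | olivetol (5-pentylbenzene-1,3-diol) | CCCCCc1cc(O)cc(O)c1 | starting material
2 | [(2,4-dihydroxy-6-pentylphenyl)methylidene]dimethylazanium chloride | CCCCCc1cc(O)cc(O)c1C=[N+](C)C.[Cl-] | intermediate
3 | 2,4-dihydroxy-6-pentylbenzaldehyde | CCCCCc1cc(O)cc(O)c1C=O | intermediate
4 | 2-hydroxy-4-methoxy-6-pentylbenzaldehyde | CCCCCc1cc(OC)cc(O)c1C=O | intermediate
5 | 2-(benzyloxy)-4-methoxy-6-pentylbenzaldehyde | CCCCCc1cc(OC)cc(OCc2ccccc2)c1C=O | intermediate
6 | 2-(benzyloxy)-4-methoxy-6-pentylphenyl formate | CCCCCc1cc(OC)cc(OCc2ccccc2)c1OC=O | intermediate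
7 | 2-(benzyloxy)-4-methoxy-6-pentylphenol | CCCCCc1cc(OC)cc(OCc2ccccc2)c1O | intermediate
8 | dimethyl 3-oxopentanedioate | COC(=O)CC(=O)CC(=O)OC | starting material
9 | dimethyl 2-acetyl-3-oxopentanedioate | COC(=O)CC(=O)C(C(C)=O)C(=O)OC | intermediate
10 | methyl 4-hydroxy-6-methyl-2-oxo-2H-pyran-5-carboxylate | COC(=O)c1c(C)oc(=O)cc1O | intermediate
11 | methyl 6-methyl-4-[(4-methylbenzenesulfonyl)oxy]-2-oxo-2H-pyran-5-carboxylate | COC(=O)c1c(C)oc(=O)cc1OS(=O)(=O)c1ccc(C)cc1 | intermediate
12 | methyl 4-[2-(benzyloxy)-4-methoxy-6-pentylphenoxy]-6-methyl-2-oxo-2H-pyran-5-carboxylate | CCCCCc1cc(OC)cc(OCc2ccccc2)c1Oc1cc(=O)oc(C)c1C(=O)OC | intermediate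
13 | 2-bromo-1,1-dimethoxyethane | COC(CBr)OC | starting material
14 | 2-bromo-1,1-bis(benzyloxy)ethane | BrCC(OCc1ccccc1)OCc1ccccc1 | intermediate
15 | 1,1-bis(benzyloxy)ethene | C=C(OCc1ccccc1)OCc1ccccc1 | intermediate
16 | methyl 8,8-bis(benzyloxy)-5-[2-(benzyloxy)-4-methoxy-6-pentylphenoxy]-1-methyl-3-oxo-2-oxabicyclo[2.2.2]oct-5-ene-6-carboxylate (racemic) | COC(=O)C1=C(Oc2c(CCCCC)cc(OC)cc2OCc2ccccc2)C2C(=O)OC1(C)CC2(OCc1ccccc1)OCc1ccccc1 | intermediate
17 | methyl 4,4-bis(benzyloxy)-6-[2-(benzyloxy)-4-methoxy-6-pentylphenoxy]-2-methylcyclohexa-1,5-diene-1-carboxylate | COC(=O)C1=C(C)CC(OCc2ccccc2)(OCc2ccccc2)C=C1Oc1c(CCCCC)cc(OC)cc1OCc1ccccc1 | intermediate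
18 | methyl 4-(benzyloxy)-2-[2-(benzyloxy)-4-methoxy-6-pentylphenoxy]-6-methylbenzoate | CCCCCc1cc(OC)cc(OCc2ccccc2)c1Oc1cc(OCc2ccccc2)cc(C)c1C(=O)OC | intermediate
19 | hexanoyl chloride | CCCCCC(Cl)=O | starting material
20 | N-methoxy-N-methylhexanamide | CCCCCC(=O)N(C)OC | intermediate
21 | methyl 4-(benzyloxy)-2-[2-(benzyloxy)-4-methoxy-6-pentylphenoxy]-6-(lithiomethyl)benzoate | [Li]Cc1cc(OCc2ccccc2)cc(Oc2c(CCCCC)cc(OC)cc2OCc2ccccc2)c1C(=O)OC | intermediate
22 | methyl 4-(benzyloxy)-2-[2-(benzyloxy)-4-methoxy-6-pentylphenoxy]-6-(2-oxoheptyl)benzoate | CCCCCC(=O)Cc1cc(OCc2ccccc2)cc(Oc2c(CCCCC)cc(OC)cc2OCc2ccccc2)c1C(=O)OC | intermediate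
23 | 6-(benzyloxy)-8-[2-(benzyloxy)-4-methoxy-6-pentylphenoxy]-3-pentyl-1H-isochromen-1-one | CCCCCc1cc2cc(OCc3ccccc3)cc(Oc3c(OCc4ccccc4)cc(OC)cc3CCCCC)c2c(=O)o1 | intermediate
24 | 6-hydroxy-8-(2-hydroxy-4-methoxy-6-pentylphenoxy)-3-pentyl-1H-isochromen-1-one | CCCCCc1cc2cc(O)cc(Oc3c(O)cc(OC)cc3CCCCC)c2c(=O)o1 | target

## Step count and risks

Total step count: 15. Longest linear sequence: 9 steps (steps 1, 2, 3, 4, 8, 11, 13, 14, 15).

**Step 11 (key step).** The most likely failure is a cycloaddition too slow to compete with decay of the dienophile. The C4 aryloxy donor raises the energy of the diene's acceptor orbital and the C6 methyl group hinders the terminus that the CH2 of 15 must attack. At the temperature required, the benzylic ketene acetal may then be lost by migration of benzyl from oxygen to carbon, by hydrolysis or by oligomerisation. Incomplete loss of benzyl alcohol from 17 is a lesser concern. The fallback sets out from 12 and replaces 15 by the silyl ketene acetal 1,1-bis(trimethylsilyloxy)ethene F1, which has no benzylic C–O bond to rearrange. The same cycloaddition and decarboxylation, loss of trimethylsilanol and desilylation on mildly acidic work-up should give methyl 2-[2-(benzyloxy)-4-methoxy-6-pentylphenoxy]-4-hydroxy-6-methylbenzoate F2. Its single free phenol is then benzylated (BnBr, K2CO3, DMF) and the route is rejoined at 18. This fallback also covers a failure to prepare or store 15 in step 10.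

**Step 8.** The hindered phenoxide may attack the sulfonyl sulfur, transferring the tosyl group and returning 10, or add reversibly at C6 with ring opening. C4 is flanked by the C5 ester, which slows the desired attack. The fallback sets out from 10, which is converted (Bu4NBr, P2O5, toluene, 100 °C) into methyl 4-bromo-6-methyl-2-oxo-2H-pyran-5-carboxylate F3. This electrophile offers no site other than carbon, and treatment with 7 and Cs2CO3 in MeCN should give 12 by the same addition–elimination.

**Step 13.** The benzylic anion 21 may add to the ester of a second molecule faster than to the modestly electrophilic amide 20, giving self-condensation products and recovered 18. The fallback sets out from 18 and returns at 23, bypassing 22.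
- The anion is first trapped with hexanal, a far faster electrophile. The resulting alkoxide lactonises to 6-(benzyloxy)-8-[2-(benzyloxy)-4-methoxy-6-pentylphenoxy]-3-pentyl-3,4-dihydro-1H-isochromen-1-one F4 (racemic).
- Base-induced β-elimination of the carboxylate (KOtBu, DMSO) opens F4 to 4-(benzyloxy)-2-[2-(benzyloxy)-4-methoxy-6-pentylphenoxy]-6-[(1E)-hept-1-en-1-yl]benzoic acid F5.
- Oxidative lactonisation with PdCl2(MeCN)2 (divalent palladium, catalytic) and 1,4-benzoquinone in THF, a known route from 2-alkenylbenzoic acids to 3-substituted isocoumarins, should then give 23.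

**Step 15.** Prolonged exposure to BCl3 may start to cleave the C4' methyl ether, and benzyl cations that escape the scavenger may alkylate the electron-rich ring B. The fallback changes the order of events and sets out from 22. Hydrogenolysis (H2, Pd/C, EtOAc), done while no reducible enol-lactone double bond is present, should give methyl 4-hydroxy-2-(2-hydroxy-4-methoxy-6-pentylphenoxy)-6-(2-oxoheptyl)benzoate F6. Acid-catalysed enol lactonisation (TsOH·H2O, toluene, reflux) then leads directly to 24; the six-membered enol lactone is expected to form faster than a seven-membered lactone through the ring-B hydroxyl.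

## Further compounds

F1 | step 11 | 1,1-bis(trimethylsilyloxy)ethene | C=C(O[Si](C)(C)C)O[Si](C)(C)C
F2 | step 11 | methyl 2-[2-(benzyloxy)-4-methoxy-6-pentylphenoxy]-4-hydroxy-6-methylbenzoate | CCCCCc1cc(OC)cc(OCc2ccccc2)c1Oc1cc(O)cc(C)c1C(=O)OC
F3 | step 8 | methyl 4-bromo-6-methyl-2-oxo-2H-pyran-5-carboxylate | COC(=O)c1c(C)oc(=O)cc1Br
F4 | step 13 | 6-(benzyloxy)-8-[2-(benzyloxy)-4-methoxy-6-pentylphenoxy]-3-pentyl-3,4-dihydro-1H-isochromen-1-one (racemic) | CCCCCC1Cc2cc(OCc3ccccc3)cc(Oc3c(OCc4ccccc4)cc(OC)cc3CCCCC)c2C(=O)O1
F5 | step 13 | 4-(benzyloxy)-2-[2-(benzyloxy)-4-methoxy-6-pentylphenoxy]-6-[(1E)-hept-1-en-1-yl]benzoic acid | CCCCC/C=C/c1cc(OCc2ccccc2)cc(Oc2c(CCCCC)cc(OC)cc2OCc2ccccc2)c1C(=O)O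
F6 | step 15 | methyl 4-hydroxy-2-(2-hydroxy-4-methoxy-6-pentylphenoxy)-6-(2-oxoheptyl)benzoate | CCCCCC(=O)Cc1cc(O)cc(Oc2c(CCCCC)cc(OC)cc2O)c1C(=O)OC
A1 | alternative 1 | methyl 1-{[6-(benzyloxy)-1-oxo-3-pentyl-1H-isochromen-8-yl]oxy}-2,4-dioxo-6-pentylcyclohexane-1-carboxylate (mixture of diastereomers) | COC(=O)C1(Oc2cc(OCc3ccccc3)cc3cc(CCCCC)oc(=O)c23)C(CCCCC)CC(=O)CC1=O
A2 | alternative 1 | (E)-non-3-en-2-one | CCCCC/C=C/C(C)=O
A3 | alternative 1 | dimethyl 2-{[6-(benzyloxy)-1-oxo-3-pentyl-1H-isochromen-8-yl]oxy}propanedioate | COC(=O)C(Oc1cc(OCc2ccccc2)cc2cc(CCCCC)oc(=O)c12)C(=O)OC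
A4 | alternative 2 | methyl 4-(benzyloxy)-2-fluoro-6-(2-methoxy-2-oxoethyl)benzoate | COC(=O)Cc1cc(OCc2ccccc2)cc(F)c1C(=O)OC
A5 | alternative 2 | 5-(benzyloxy)-3-fluoro-2-(trimethylsilyl)phenyl trifluoromethanesulfonate | C[Si](C)(C)c1c(F)cc(OCc2ccccc2)cc1OS(=O)(=O)C(F)(F)F
A6 | alternative 3 | 8-[2-(benzyloxy)-4-methoxy-6-pentylphenoxy]-6-hydroxy-3-pentyl-1H-isochromen-1-one | CCCCCc1cc2cc(O)cc(Oc3c(OCc4ccccc4)cc(OC)cc3CCCCC)c2c(=O)o1
A7 | alternative 3 | 4-[2-(benzyloxy)-4-methoxy-6-pentylphenoxy]-6-(2,4-dioxononyl)-2H-pyran-2-one | CCCCCC(=O)CC(=O)Cc1cc(Oc2c(CCCCC)cc(OC)cc2OCc2ccccc2)cc(=O)o1
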